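The exocyclic enol lactone of the furanone ring (ring oxygen O1–C5=CH–aryl) is the hydrocarboxylation retron of an aryl alkyne, so the bond between the benzylidene CH and the ipso carbon of the 3-bromo-4-methoxyphenyl ring is made as an aryl–alkynyl bond. In one operation, Sonogashira coupling of 2-bromo-4-iodoanisole with the terminal enynoic acid (E)-3-(4-hydroxyphenyl)pent-2-en-4-ynoic acid forms that bond, and the resulting aryl enynoic acid closes 5-exo-dig to the furanone with Z geometry. The open-chain precursor, carboxyl cis to ethynyl, comes from 4-iodophenyl acetate by propiolate coupling, anti hydroiodination, alkynylation and global deprotection.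

Key step: step 5

Remark: in every open-chain enyne of the route the ester or carboxyl group is cis to the alkynyl group; the CIP descriptor changes (Z, E, Z) only because the priority of the alkynyl group against the aryl group changes with its substituent. Compounds 1, 2, 5 and 8 are taken as commercial.

Step 1
Reactants: 1 4-iodophenyl acetate; 2 methyl propiolate
Product: 3 methyl 3-(4-acetoxyphenyl)prop-2-ynoate
Conditions: PdCl2(PPh3)2 (2 mol%), CuI (4 mol%), K2CO3 (2 equiv), THF, 65 °C; 2 in excess, added in portions
Reagents that add atoms: none
Why: Sonogashira coupling of an aryl iodide with a propiolate under amine-free carbonate conditions, which should suppress amine-triggered oligomerisation of the ynoate and leave the aryl acetate intact.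

Step 2
Reactants: 3 methyl 3-(4-acetoxyphenyl)prop-2-ynoate
Product: 4 methyl (Z)-3-(4-acetoxyphenyl)-3-iodoprop-2-enoate (iodine cis to the ester)
Conditions: NaI, AcOH, 110 °C
Reagents that add atoms: sodium iodide, [Na+].[I-]
Why: Conjugate hydroiodination of an alkynoate: iodide adds to the aryl-bearing β-carbon and the allenolate is protonated on the face away from iodine, so overall anti addition of HI should place iodine cis to the ester.

Step 3
Reactants: 4 methyl (Z)-3-(4-acetoxyphenyl)-3-iodoprop-2-enoate; 5 (trimethylsilyl)acetylene
Product: 6 methyl (Z)-3-(4-acetoxyphenyl)-5-(trimethylsilyl)pent-2-en-4-ynoate (ester cis to the silylethynyl group)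
Conditions: PdCl2(PPh3)2 (3 mol%), CuI (5 mol%), Et3N, THF, rt
Reagents that add atoms: none
Why: Sonogashira coupling of an activated alkenyl iodide should proceed at room temperature with retention of alkene geometry, and the aryl acetate tolerates triethylamine in an aprotic solvent.

Step 4
Reactants: 6 methyl (Z)-3-(4-acetoxyphenyl)-5-(trimethylsilyl)pent-2-en-4-ynoate
Product: 7 (E)-3-(4-hydroxyphenyl)pent-2-en-4-ynoic acid (carboxyl cis to the ethynyl group)
Conditions: LiOH·H2O (5 equiv), THF/MeOH/H2O, 0 °C to rt; then 1 M HCl to pH 3; used promptly
Reagents that add atoms: lithium hydroxide, [Li+].[OH-]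
Why: Saponification of the methyl ester, cleavage of the aryl acetate and protodesilylation of the alkynylsilane should occur in one basic operation; the geometry is retained, and if the phenoxide allowed any equilibration, the isomer with carboxyl cis to the slim ethynyl group should be the favoured one.

Step 5
Reactants: 7 (E)-3-(4-hydroxyphenyl)pent-2-en-4-ynoic acid; 8 2-bromo-4-iodoanisole
Product: 10 target, via arylated enynoic acid 9 (not isolated)
Conditions: Pd(PPh3)4 (5 mol%), CuI (10 mol%), Et3N (4 equiv), MeCN, argon, rt then 50 °C
Reagents that add atoms: none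
Why: Zerovalent palladium inserts into the C–I bond of 8, the copper acetylide of 7 (RC≡C–Cu) transmetalates and reductive elimination forges the aryl–C(sp) bond to give 9; monovalent copper or divalent palladium then π-activates the new aryl alkyne, the cis-disposed triethylammonium carboxylate adds anti across it and protodemetalation releases 10. The closest known reaction type is the tandem Sonogashira coupling–lactonization of (Z)-3-iodoalkenoic acids with terminal alkynes, which passes through the same kind of (Z)-2-en-4-ynoic acid; here the roles of halide and alkyne partner are exchanged. The furanone ring closes by 5-exo-dig attack of the carboxylate oxygen on C4 of the enyne. No stereocenter is formed; the Z geometry of the exocyclic alkene follows from anti addition of O and H across the alkyne, which leaves the aryl group cis to the ring oxygen, and Z is also the thermodynamically preferred isomer. The step needs iodide-over-bromide chemoselectivity (secured by the weaker C–I bond and the mild temperature), coupling before cyclization (secured by CuI, which routes the terminal alkyne through its acetylide instead of carboxylate attack on an alkyne bound to ArPd(PPh3)2I, a path that would give the E isomer) and 5-exo over 6-endo closure (secured by the cis enoate geometry, which holds the carboxylate oxygen next to C4).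

Compound list
1 | 4-iodophenyl acetate | CC(=O)Oc1ccc(I)cc1 | starting material
2 | methyl propiolate | C#CC(=O)OC | starting material
3 | methyl 3-(4-acetoxyphenyl)prop-2-ynoate | COC(=O)C#Cc1ccc(OC(C)=O)cc1 | intermediate
4 | methyl (Z)-3-(4-acetoxyphenyl)-3-iodoprop-2-enoate | COC(=O)/C=C(\I)c1ccc(OC(C)=O)cc1 | intermediate
5 | (trimethylsilyl)acetylene | C#C[Si](C)(C)C | starting material
6 | methyl (Z)-3-(4-acetoxyphenyl)-5-(trimethylsilyl)pent-2-en-4-ynoate | COC(=O)/C=C(\C#C[Si](C)(C)C)c1ccc(OC(C)=O)cc1 | intermediate
7 | (E)-3-(4-hydroxyphenyl)pent-2-en-4-ynoic acid | OC(=O)/C=C(\C#C)c1ccc(O)cc1 | intermediate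
8 | 2-bromo-4-iodoanisole | COc1ccc(I)cc1Br | starting material
9 | (Z)-5-(3-bromo-4-methoxyphenyl)-3-(4-hydroxyphenyl)pent-2-en-4-ynoic acid (carboxyl cis to the arylethynyl group) | COc1ccc(C#C/C(=C\C(=O)O)c2ccc(O)cc2)cc1Br | intermediate
10 | (Z)-5-[(3-bromo-4-methoxyphenyl)methylidene]-4-(4-hydroxyphenyl)furan-2(5H)-one | COc1ccc(/C=C2\OC(=O)C=C2c2ccc(O)cc2)cc1Br | target

Total step count: 5
Longest linear sequence: 5 steps (1 to 10)

Steps most likely to fail

Step 5. The terminal enynoic acid may cyclize before it couples. Carboxylate attack on the alkyne bound to the arylpalladium iodide would lead to the E isomer, and plain cycloisomerization would give the 5-methylene furanone. The coupled acid may also close 6-endo to a 2-pyranone. The fallback separates coupling from ring closure and lets a silver salt do the closure. It sets out from 6: K2CO3 in MeOH at 0 °C to rt should remove the silyl group and the acetate but keep the methyl ester, giving methyl (E)-3-(4-hydroxyphenyl)pent-2-en-4-ynoate F1. As an ester F1 cannot lactonize, so Sonogashira coupling with 8 (PdCl2(PPh3)2, CuI, Et3N, THF, rt) should give methyl (Z)-5-(3-bromo-4-methoxyphenyl)-3-(4-hydroxyphenyl)pent-2-en-4-ynoate F2, forming the same aryl–alkynyl bond. LiOH in THF/H2O should then give acid 9, this time isolated, and Ag2CO3 (10 mol%) in DMF at rt should close it 5-exo-dig by anti addition. The fallback comes back to the route at 10.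

Step 1. Oligomerisation of the propiolate and conjugate additions to it under the basic coupling conditions may outrun the cross-coupling, and the acetate may be partly lost. The fallback couples at the alcohol oxidation level and oxidizes afterwards. It sets out from 1: Sonogashira coupling with propargyl alcohol (PdCl2(PPh3)2, CuI, Et3N, THF, rt) should give 4-(3-hydroxyprop-1-yn-1-yl)phenyl acetate F3. Jones oxidation (CrO3, H2SO4, acetone, 0 °C) should give 3-(4-acetoxyphenyl)prop-2-ynoic acid F4, and methylation with trimethylsilyldiazomethane (toluene/MeOH, rt) comes back to the route at 3.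

Step 2. Anti addition of HI may be slow on the donor-substituted aryl ynoate, and prolonged heating in acid may erode the Z geometry or cleave the esters. The fallback sets the geometry through a chelated enolate instead. It sets out from 3: hydration at the aryl-bearing carbon (Ph3PAuCl/AgOTf cat., H2O, 1,4-dioxane, 60 °C) should give methyl 3-(4-acetoxyphenyl)-3-oxopropanoate F5. Triflation of its lithium-chelated Z-enolate (LiOTf, Et3N, Tf2O, CH2Cl2, 0 °C) should give methyl (Z)-3-(4-acetoxyphenyl)-3-(trifluoromethylsulfonyloxy)prop-2-enoate F6, with the triflate cis to the ester. Sonogashira coupling of F6 with 5 (PdCl2(PPh3)2, CuI, Et3N, THF, rt) proceeds with retention and comes back to the route at 6.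

Further compounds
F1 | step 5 | methyl (E)-3-(4-hydroxyphenyl)pent-2-en-4-ynoate | COC(=O)/C=C(\C#C)c1ccc(O)cc1
F2 | step 5 | methyl (Z)-5-(3-bromo-4-methoxyphenyl)-3-(4-hydroxyphenyl)pent-2-en-4-ynoate | COC(=O)/C=C(\C#Cc1ccc(OC)c(Br)c1)c1ccc(O)cc1
F3 | step 1 | 4-(3-hydroxyprop-1-yn-1-yl)phenyl acetate | CC(=O)Oc1ccc(C#CCO)cc1
F4 | step 1 | 3-(4-acetoxyphenyl)prop-2-ynoic acid | CC(=O)Oc1ccc(C#CC(=O)O)cc1
F5 | step 2 | methyl 3-(4-acetoxyphenyl)-3-oxopropanoate | COC(=O)CC(=O)c1ccc(OC(C)=O)cc1
F6 | step 2 | methyl (Z)-3-(4-acetoxyphenyl)-3-(trifluoromethylsulfonyloxy)prop-2-enoate | COC(=O)/C=C(\OS(=O)(=O)C(F)(F)F)c1ccc(OC(C)=O)cc1
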